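The data were computed for an exercise, noise included.

in all of them: solid substrate 0.25 M

| charge | catalyst | temperature | remark | time |
|---|---|---|---|---|
| eta | 0.25 mM | 25 °C | the very flask that is asked about, followed so far |  |
| epsilon | 0.38 mM | 31 °C | run made earlier |  |
| flask | 0.25 mM | 25 °C |  | 8.0 d |

- eta (time / d: target / %): 0.417: 16; 0.625: 28; 1.04: 35; 1.67: 33; 3.00: 31; 5.00: 33
- epsilon (time / h: target / %): 3.00: 4; 8.00: 19; 15.0: 35; 25.0: 40; 30.0: 44; 40.0: 41

(readings scatter by 1.5 percentage points)

- dusk: change nothing and wait 2.5 d more
- midnight: at 8.0 d take out 90 % of the target then present, then wait 2.5 d
- noon: at 8.0 d add catalyst, 100 % of the amount charged, then wait 2.5 d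
- winter: at 8.0 d raise the temperature by 20 K, then wait 2.5 d

- solid substrate is a solid; its amount is given per volume of the solution
- what is taken out of target is counted as made
- the numbers in the tables scatter by 1.5 percentage points (one standard deviation)
- steps under discussion: starting material + catalyst <-> target + catalyst; starting material + catalyst <-> isomer of the product A + catalyst; starting material + catalyst <-> isomer of the product B + catalyst; starting material <-> dormant form; solid substrate <-> starting material
- at the start none of the solid substrate is in solution
- additions bring no volume worth counting

* target, in percent of the solid substrate first charged, at 8.0 d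
* what to do for the largest gain in target; "none" if nothing gains more than 2 percentage points (dusk / midnight / noon / winter / none)
* target present, with what was taken out counted in, in percent of the solid substrate first charged, after midnight
* target present, with what was taken out counted in, in percent of the solid substrate first charged, after noon

**Blind spot.** I cannot see the rest of the charge in the eta flask, since its readings give target and leave the other forms unmeasured. So I reckon with target against that rest. From 1.04 d on, the eta readings average 33.0 %. From 25.0 h on, the epsilon readings average 41.7 %.

**Plateau odds.** The eta flask gives 0.493 for the plateau odds, target at its level over the rest of the charge. The epsilon run gives 0.714. I take the plateau as a balance among dissolved forms (thermodynamic control), so waiting and catalyst leave the odds alone. The eta flask levelled by 1.04 d, earlier than 8.0 d, so I commit to 33.0 % at 8.0 d and after noon.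

**Taking out.** I compute midnight as a correction. My estimate assumes that target returns within the wait to the same share of the pool that remains; the gain is then 20 percentage points, and the count reaches 52.9 %. The wait of 2.5 d is longer than the 1.04 d the eta flask took to level.

**Warming.** Taking ln of the odds as straight in temperature, a rise of 20 K gives odds of 1.70. Target is then 63.0 %, a gain of 30 points, larger than midnight's. I choose winter.

**Weak link.** Suppose instead that solid substrate stays undissolved in the eta flask. Midnight then refills in full and gains 30 points, while target scales with temperature and winter gains 39 points, still more. The ranking stands either way.

**The forecast.** It gives 32.5 %, midnight, 60 % after midnight and 33 % after noon, holding that “undissolved solid pins the starting material at saturation”. It parts from my reckoning on the best option and on midnight.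

**The flask.** It gives 30.8 % at 8.0 d, 30.8 % after noon and 47.6 % after midnight, less than my 52.9 %. The best option is winter, which gains 33 points against my 30 points and beats midnight's 17 points.

    starting material + catalyst ⇌ target + catalyst, rate k1*[starting material]*[catalyst] forward; the back reaction follows from the equilibrium constant (K = 1.90, k = 4.50 /M/min, Ea = 43.0 kJ/mol, ΔH = 38.0 kJ/mol)
    starting material + catalyst ⇌ isomer of the product A + catalyst, rate k2*[starting material]*[catalyst] forward; the back reaction follows from the equilibrium constant (K = 0.0690, k = 1.50 /M/min, Ea = 51.0 kJ/mol, ΔH = −80.0 kJ/mol)
    starting material + catalyst ⇌ isomer of the product B + catalyst, rate k3*[starting material]*[catalyst] forward; the back reaction follows from the equilibrium constant (K = 1.30, k = 2.10 /M/min, Ea = 54.0 kJ/mol, ΔH = 3.00 kJ/mol)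
    starting material ⇌ dormant form (K = 1.90, k = 0.00100 /min, Ea = 95.0 kJ/mol, ΔH = −59.0 kJ/mol)
    solid substrate ⇌ starting material, rate k5*(cs5 - [starting material]) while solid is left; crystals form when [starting material] > cs5 (solubility = 0.230 M, k = 0.00240 /min)
    (constants at 25 °C)

**Dissolving first.** Half the dissolving turnover is done by 0.203 d, well before 8.0 d, and solid substrate stands at 0 % after 0.800 d. Carried to a repeat at 50 °C, the plateau odds become 2.32, or target 69.9 %, and that repeat holds 69.5 %.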